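## Retrosynthetic overview

1. Feature: the spiro carbon (C5) lies between the vinyl carbon C10, which carries the CH2O-angelate, and the methyl-bearing CH (C4), and it is shared with the cyclopentane carrying the cis-fused α-methylene lactone. The skeleton is thus a eudesman-8β,12-olide whose C9 methylene has moved from the angular carbon C10 to the ring-fusion carbon C5.
2. Endgame: angelate ester (Yamaguchi) ⇐ primary C14–OH ⇐ SeO2 oxidation of the vinyl methyl; O3 is carried as a silyl ether.
3. Key disconnection: C5–C9 and C2–O bonds ⇐ cis-fused 5β-hydroxy-3α-silyloxy-eudesma-1,11(13)-dien-8β,12-olide, by ionisation, 1,2-alkyl shift and hydration of the allyl cation.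
4. Precursor ⇐ dehydrogenation and directed reduction of a 5β-hydroxy-3-ketone; lactone ⇐ iodolactonisation of a C8=C9 alkene by the acrylic acid made from the isopropenyl group.
5. Ring order: ring B is carvone; ring A by deconjugative Michael addition to ethyl vinyl ketone and aldol closure (ketol kept); then the lactone ring; last, ring B is contracted to the cyclopentane.

Key step: step 12

Assumption: eudesmane numbering (C1–C15) and its α/β descriptors (β = face of the C10 methyl in the decalin) are kept for all intermediates, including the rearranged 9(10→5)abeo-eudesmanes.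

## Route

Step 1
Reactants: 1 (R)-(−)-carvone; 2 (R)-(+)-1-phenylethylamine
Product: 3 carvone (R)-1-phenylethylimine
Conditions: 4 Å molecular sieves, pyridinium p-toluenesulfonate (cat.), toluene, 60 °C
Reagents that add atoms: none
Why: Imine condensation of the enone carbonyl with the primary amine under water removal should give the conjugated 1-azadiene without touching the carvone stereocentre.

Step 2
Reactants: 3 carvone (R)-1-phenylethylimine; 4 ethyl vinyl ketone
Product: 6 (2R,5S)-2-methyl-2-(3-oxopentyl)-5-(prop-1-en-2-yl)cyclohex-3-en-1-one, via adduct imine 5 (not isolated)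
Conditions: THF, 40 °C; then AcOH/H2O, 25 °C
Reagents that add atoms: water, O
Why: Auxiliary-controlled aza-ene-type Michael addition through the fully conjugated secondary dienamine tautomer should take place at the methyl-bearing α-carbon, creating quaternary C10 and leaving the ring alkene deconjugated at C8=C9; the (R)-phenylethyl group and the isopropenyl group both send the acceptor to the face anti to isopropenyl, and mild acid then hydrolyses the adduct imine.

Step 3
Reactants: 6 (2R,5S)-2-methyl-2-(3-oxopentyl)-5-(prop-1-en-2-yl)cyclohex-3-en-1-one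
Product: 7 5β-hydroxy-4αH-eudesma-8,11(13)-dien-3-one (cis-fused ketol)
Conditions: NaOMe (0.2 equiv), MeOH, 0 °C
Reagents that add atoms: none
Why: Intramolecular aldol addition (a Robinson annulation stopped before dehydration) of the ethyl ketone enolate to the ring carbonyl should give the cis-fused ketol; because aldol and enolisation are reversible the thermodynamic isomer is collected, with 5-OH cis to the angular methyl and the C4 methyl equatorial (β) in the conformer that keeps the isopropenyl group pseudo-equatorial.

Step 4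
Reactants: 7 5β-hydroxy-4αH-eudesma-8,11(13)-dien-3-one
Product: 8 5β,12-dihydroxy-4αH-eudesma-8,11(13)-dien-3-one
Conditions: SeO2 (0.3 equiv), t-BuOOH, CH2Cl2, 25 °C
Reagents that add atoms: tert-butyl hydroperoxide, CC(C)(C)OO (one oxygen atom, passed on through selenium dioxide, O=[Se]=O)
Why: Catalytic SeO2 allylic hydroxylation (ene reaction, then [2,3]-sigmatropic shift) should occur at the methyl group of the 1,1-disubstituted isopropenyl alkene, the most reactive alkene present, leaving the ketol and the ring alkene alone.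

Step 5
Reactants: 8 5β,12-dihydroxy-4αH-eudesma-8,11(13)-dien-3-one
Product: 9 5β-hydroxy-3-oxo-4αH-eudesma-8,11(13)-dien-12-al
Conditions: MnO2, CH2Cl2, 25 °C
Reagents that add atoms: none
Why: MnO2 oxidation is selective for the primary allylic alcohol and should give the enal while the tertiary alcohol stays inert.

Step 6
Reactants: 9 5β-hydroxy-3-oxo-4αH-eudesma-8,11(13)-dien-12-al
Product: 10 5β-hydroxy-3-oxo-4αH-eudesma-8,11(13)-dien-12-oic acid
Conditions: NaClO2, NaH2PO4, 2-methyl-2-butene, t-BuOH/H2O, 0 to 25 °C
Reagents that add atoms: sodium chlorite, [Na+].[O-]Cl=O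
Why: Pinnick oxidation should convert the enal into the acrylic acid under buffered conditions, the scavenger alkene removing hypochlorous acid so that the substrate alkenes survive.

Step 7
Reactants: 10 5β-hydroxy-3-oxo-4αH-eudesma-8,11(13)-dien-12-oic acid
Product: 11 5β-hydroxy-9α-iodo-3-oxo-4αH-eudesm-11(13)-en-8β,12-olide
Conditions: I2, NaHCO3, MeCN/H2O, 0 °C, dark
Reagents that add atoms: iodine, II
Why: Iodolactonisation, in which the β-disposed carboxylate opens the α-iodonium ion of C8=C9 in a 5-exo, trans-diaxial manner, should place the lactone oxygen at C8 cis to the C7 side chain (8β) and iodine at C9α.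

Step 8
Reactants: 11 5β-hydroxy-9α-iodo-3-oxo-4αH-eudesm-11(13)-en-8β,12-olide
Product: 12 5β-hydroxy-3-oxo-4αH-eudesm-11(13)-en-8β,12-olide
Conditions: Bu3SnH, azobisisobutyronitrile (cat.), benzene, 80 °C
Reagents that add atoms: none
Why: Radical chain deiodination should remove the secondary iodide without touching a stereocentre; it is run while ring A is still saturated so that the C9 radical has no neighbouring π bond into which it could rearrange.

Step 9
Reactants: 12 5β-hydroxy-3-oxo-4αH-eudesm-11(13)-en-8β,12-olide
Product: 13 5β-hydroxy-3-oxo-4αH-eudesma-1,11(13)-dien-8β,12-olide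
Conditions: 2-iodoxybenzoic acid (IBX), 4-methoxypyridine N-oxide, DMSO, 25 to 40 °C
Reagents that add atoms: none
Why: IBX dehydrogenation through the ketone enol should introduce C1=C2, the only place where an endocyclic enone can form because C5 is fully substituted, without oxidising the tertiary alcohol or the methylene lactone.

Step 10
Reactants: 13 5β-hydroxy-3-oxo-4αH-eudesma-1,11(13)-dien-8β,12-olide
Product: 14 3α,5β-dihydroxy-4αH-eudesma-1,11(13)-dien-8β,12-olide
Conditions: Me4NBH(OAc)3, MeCN/AcOH, −30 °C
Reagents that add atoms: none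
Why: Evans–Saksena reduction, in which the axial 5β-hydroxyl binds boron and delivers hydride intramolecularly to the β face of C3, should give the 1,3-anti diol (3α-OH) by 1,2-reduction and leave the methylene lactone untouched.

Step 11
Reactants: 14 3α,5β-dihydroxy-4αH-eudesma-1,11(13)-dien-8β,12-olide
Product: 15 3α-(tert-butyldiphenylsilyloxy)-5β-hydroxy-4αH-eudesma-1,11(13)-dien-8β,12-olide
Conditions: t-BuPh2SiCl, imidazole, DMF, 25 °C
Reagents that add atoms: tert-butyl(chloro)diphenylsilane, CC(C)(C)[Si](Cl)(c1ccccc1)c1ccccc1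
Why: Silylation with the bulky chlorosilane should take the secondary allylic alcohol and leave the tertiary 5-OH free; the tert-butyldiphenylsilyl group is used because it withstands BF3 and shields the α face of C2.

Step 12
Reactants: 15 3α-(tert-butyldiphenylsilyloxy)-5β-hydroxy-4αH-eudesma-1,11(13)-dien-8β,12-olide
Product: 16 2β-hydroxy-3α-(tert-butyldiphenylsilyloxy)-9(10→5)abeo-eudesma-1(10),11(13)-dien-8β,12-olide
Conditions: BF3·OEt2 (0.3 equiv), CH2Cl2 saturated with H2O, −40 to −10 °C; then aq. NaHCO3
Reagents that add atoms: water, O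
Why: Acid-assisted ionisation of the tertiary C5–OH is accompanied by a Wagner–Meerwein 1,2-shift of the antiperiplanar C9–C10 bond to C5, and the resulting tertiary allyl cation (C10–C1–C2) is hydrated at C2; the closest known reaction type is the acid-induced ring contraction of cis-fused eudesmane derivatives to spirovetivanes. The cyclopentane (C5–C6–C7–C8–C9) is closed by this suprafacial 1,2-alkyl shift, a ring contraction through a three-centre transition state and not an exo or endo cyclisation. The spiro centre C5 is set with inversion, because in the preferred cis-decalin conformer (C7–C11 bond equatorial, C4 and C10 methyls not syn-diaxial) the C9–C10 bond is anti to the C5–O bond, which is axial on ring A. C2 is set by water approaching anti to the 3α-silyloxy group, and since the secondary allylic alcohol can re-ionise, the trans-diequatorial 2β,3α isomer is also the thermodynamic product. The step needs the alkyl shift to outrun the equally antiperiplanar hydride shift from C4 and simple proton loss; the C1=C2 bond secures this by making the cation after C9 migration allylic, and the C3 oxygen does so by destabilising a cation at C4. Water adds at the secondary terminus and not at the hindered tertiary terminus next to the spiro carbon, which leaves the trisubstituted C10=C1 alkene.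

Step 13
Reactants: 16 2β-hydroxy-3α-(tert-butyldiphenylsilyloxy)-9(10→5)abeo-eudesma-1(10),11(13)-dien-8β,12-olide
Product: 17 2β,14-dihydroxy-3α-(tert-butyldiphenylsilyloxy)-9(10→5)abeo-eudesma-1(10),11(13)-dien-8β,12-olide
Conditions: SeO2 (0.5 equiv), t-BuOOH, CH2Cl2, 0 to 25 °C
Reagents that add atoms: tert-butyl hydroperoxide, CC(C)(C)OO (one oxygen atom, passed on through selenium dioxide, O=[Se]=O)
Why: SeO2 allylic hydroxylation of the trisubstituted C10=C1 alkene should occur at the only allylic C–H on its more substituted end, the C14 methyl (C5 is quaternary), while the electron-poor methylene lactone is inert.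

Step 14
Reactants: 17 2β,14-dihydroxy-3α-(tert-butyldiphenylsilyloxy)-9(10→5)abeo-eudesma-1(10),11(13)-dien-8β,12-olide; 18 angelic acid
Product: 20 14-angeloyloxy-2β-hydroxy-3α-(tert-butyldiphenylsilyloxy)-9(10→5)abeo-eudesma-1(10),11(13)-dien-8β,12-olide, via mixed anhydride 19 (not isolated)
Conditions: 18, 2,4,6-trichlorobenzoyl chloride, Et3N, toluene, 25 °C; then 17, 75 °C (no DMAP)
Reagents that add atoms: none
Why: Yamaguchi esterification through the mixed anhydride should acylate the unhindered primary allylic alcohol in preference to the secondary 2-OH next to the silyl ether, and leaving out DMAP avoids Z to E isomerisation of the angelate.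

Step 15
Reactants: 20 14-angeloyloxy-2β-hydroxy-3α-(tert-butyldiphenylsilyloxy)-9(10→5)abeo-eudesma-1(10),11(13)-dien-8β,12-olide
Product: 21 14-angeloyloxy-2β,3α-dihydroxy-9(10→5)abeo-eudesma-1(10),11(13)-dien-8β,12-olide (CNP0224912.1)
Conditions: HF·pyridine, pyridine, THF, 0 to 25 °C
Reagents that add atoms: none
Why: Fluoride-mediated desilylation under buffered acidic conditions should free the 3α-OH without acyl migration, angelate isomerisation or conjugate addition to the methylene lactone.

## Compound list

1 | (R)-(−)-carvone | CC1=CC[C@H](CC1=O)C(C)=C | starting material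
2 | (R)-(+)-1-phenylethylamine | C[C@@H](N)c1ccccc1 | starting material
3 | N-[(5R)-2-methyl-5-(prop-1-en-2-yl)cyclohex-2-en-1-ylidene]-(1R)-1-phenylethanamine | CC1=CC[C@H](CC1=N[C@H](C)c2ccccc2)C(C)=C | intermediate
4 | ethyl vinyl ketone (pent-1-en-3-one) | CCC(=O)C=C | starting material
5 | (1R)-1-phenylethylimine of 6 (Michael adduct imine) | CCC(=O)CC[C@]1(C)C=C[C@H](CC1=N[C@H](C)c2ccccc2)C(C)=C | intermediate
6 | (2R,5S)-2-methyl-2-(3-oxopentyl)-5-(prop-1-en-2-yl)cyclohex-3-en-1-one (oxopentyl chain trans to isopropenyl) | CCC(=O)CC[C@]1(C)C=C[C@H](CC1=O)C(C)=C | intermediate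
7 | 5β-hydroxy-4αH-eudesma-8,11(13)-dien-3-one (cis-fused; 4-CH3, 5-OH, 10-CH3 and 7-isopropenyl all β) | CC(=C)[C@@H]1C=C[C@@]2(C)CCC(=O)[C@H](C)[C@@]2(O)C1 | intermediate
8 | 5β,12-dihydroxy-4αH-eudesma-8,11(13)-dien-3-one | OCC(=C)[C@@H]1C=C[C@@]2(C)CCC(=O)[C@H](C)[C@@]2(O)C1 | intermediate
9 | 5β-hydroxy-3-oxo-4αH-eudesma-8,11(13)-dien-12-al | O=CC(=C)[C@@H]1C=C[C@@]2(C)CCC(=O)[C@H](C)[C@@]2(O)C1 | intermediate
10 | 5β-hydroxy-3-oxo-4αH-eudesma-8,11(13)-dien-12-oic acid | OC(=O)C(=C)[C@@H]1C=C[C@@]2(C)CCC(=O)[C@H](C)[C@@]2(O)C1 | intermediate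
11 | 5β-hydroxy-9α-iodo-3-oxo-4αH-eudesm-11(13)-en-8β,12-olide (cis lactone, 7αH, 8αH) | C=C1C(=O)O[C@@H]2[C@@H](I)[C@@]3(C)CCC(=O)[C@H](C)[C@@]3(O)C[C@H]12 | intermediate
12 | 5β-hydroxy-3-oxo-4αH-eudesm-11(13)-en-8β,12-olide | C=C1C(=O)O[C@@H]2C[C@@]3(C)CCC(=O)[C@H](C)[C@@]3(O)C[C@H]12 | intermediate
13 | 5β-hydroxy-3-oxo-4αH-eudesma-1,11(13)-dien-8β,12-olide | C=C1C(=O)O[C@@H]2C[C@@]3(C)C=CC(=O)[C@H](C)[C@@]3(O)C[C@H]12 | intermediate
14 | 3α,5β-dihydroxy-4αH-eudesma-1,11(13)-dien-8β,12-olide | C=C1C(=O)O[C@@H]2C[C@@]3(C)C=C[C@@H](O)[C@H](C)[C@@]3(O)C[C@H]12 | intermediate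
15 | 3α-(tert-butyldiphenylsilyloxy)-5β-hydroxy-4αH-eudesma-1,11(13)-dien-8β,12-olide (cis-fused key-step precursor) | C=C1C(=O)O[C@@H]2C[C@@]3(C)C=C[C@@H](O[Si](c4ccccc4)(c4ccccc4)C(C)(C)C)[C@H](C)[C@@]3(O)C[C@H]12 | intermediate
16 | 2β-hydroxy-3α-(tert-butyldiphenylsilyloxy)-9(10→5)abeo-eudesma-1(10),11(13)-dien-8β,12-olide (spiro at C5; vinyl methyl on C10) | C=C1C(=O)O[C@@H]2C[C@@]3(C[C@H]12)C(C)=C[C@H](O)[C@@H](O[Si](c4ccccc4)(c4ccccc4)C(C)(C)C)[C@@H]3C | intermediate
17 | 2β,14-dihydroxy-3α-(tert-butyldiphenylsilyloxy)-9(10→5)abeo-eudesma-1(10),11(13)-dien-8β,12-olide | C=C1C(=O)O[C@@H]2C[C@@]3(C[C@H]12)C(CO)=C[C@H](O)[C@@H](O[Si](c4ccccc4)(c4ccccc4)C(C)(C)C)[C@@H]3C | intermediate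
18 | angelic acid ((Z)-2-methylbut-2-enoic acid) | C/C=C(/C)C(=O)O | starting material
19 | angelic 2,4,6-trichlorobenzoic anhydride | C/C=C(/C)C(=O)OC(=O)c1c(Cl)cc(Cl)cc1Cl | intermediate
20 | 14-angeloyloxy-2β-hydroxy-3α-(tert-butyldiphenylsilyloxy)-9(10→5)abeo-eudesma-1(10),11(13)-dien-8β,12-olide | C=C1C(=O)O[C@@H]2C[C@@]3(C[C@H]12)C(COC(=O)/C(C)=C\C)=C[C@H](O)[C@@H](O[Si](c4ccccc4)(c4ccccc4)C(C)(C)C)[C@@H]3C | intermediate
21 | 14-angeloyloxy-2β,3α-dihydroxy-9(10→5)abeo-eudesma-1(10),11(13)-dien-8β,12-olide (CNP0224912.1) | C=C1C(=O)O[C@@H]2C[C@@]3(C[C@H]12)C(COC(=O)/C(C)=C\C)=C[C@H](O)[C@@H](O)[C@@H]3C | target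

## Step count and risks

Total step count: 15. Longest linear sequence: 15 steps, from 1.

Steps most likely to fail:

Step 12. After the shift the allyl cation may lose a proton from the C14 methyl faster than it is hydrated, and water may add without positional or facial control. The fallback sets out from 15 and comes back to the route at 17. 15 is ionised under anhydrous conditions (BF3·OEt2, 4 Å molecular sieves, CH2Cl2, −40 °C) so that the shift ends deliberately in proton loss to the exocyclic diene 3α-(tert-butyldiphenylsilyloxy)-9(10→5)abeo-eudesma-1,10(14),11(13)-trien-8β,12-olide F1. mCPBA (NaHCO3, CH2Cl2, 0 °C) should epoxidise its electron-rich 1,1-disubstituted C10=C14 bond, not the methylene lactone, to give the vinyl epoxide F2; either epimer at C10 serves. HClO4 (cat.) in THF/H2O at 0 °C then opens the tertiary allylic C10–O bond and water adds at C2 anti to the silyloxy group (conjugate opening of a vinyl epoxide). This gives 17 directly and makes step 13 unnecessary.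

Step 2. The imine may react through its cross-conjugated enamine tautomer at the C6 methylene instead of the methyl-bearing carbon, or add with poor facial control. The fallback sets out from 1 and 4 and comes back at 6. 1 and cyclohexylamine give the N-cyclohexylimine F3, and 4 is converted with HBr and ethylene glycol into 2-(2-bromoethyl)-2-ethyl-1,3-dioxolane F4. F3 is deprotonated with LiN(iPr)2 in THF and equilibrated to the extended aza-dienolate, which is alkylated by F4 at the α-carbon anti to the isopropenyl group (deconjugative metalloenamine alkylation) to give the imine ketal F5. Aqueous oxalic acid cleaves imine and dioxolane to 6, with removal of the minor C2 epimer if needed.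

Step 13. The oxidation may run past the alcohol to the enal and may also attack the free allylic 2-OH, giving mixtures and poor recovery. The fallback sets out from 16 and comes back at 17. The oxidation is driven on purpose to the aldehyde level (SeO2, 1,4-dioxane, 60 °C) to give the C14 enal F6. NaBH4/CeCl3·7H2O in MeOH at −78 °C (Luche reduction) should then reduce the aldehyde 1,2 without conjugate reduction of the methylene lactone, returning 17.

Further compounds
F1 | step 12 | 3α-(tert-butyldiphenylsilyloxy)-9(10→5)abeo-eudesma-1,10(14),11(13)-trien-8β,12-olide | C=C1C(=O)O[C@@H]2C[C@@]3(C[C@H]12)C(=C)C=C[C@@H](O[Si](c4ccccc4)(c4ccccc4)C(C)(C)C)[C@@H]3C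
F2 | step 12 | 10,14-epoxide of F1 (either epimer at C10) | C=C1C(=O)O[C@@H]2C[C@@]3(C[C@H]12)C4(CO4)C=C[C@@H](O[Si](c5ccccc5)(c5ccccc5)C(C)(C)C)[C@@H]3C
F3 | step 2 | carvone N-cyclohexylimine | CC1=CC[C@H](CC1=NC2CCCCC2)C(C)=C
F4 | step 2 | 2-(2-bromoethyl)-2-ethyl-1,3-dioxolane | CCC1(CCBr)OCCO1
F5 | step 2 | N-cyclohexylimine of (2R,5S)-2-[2-(2-ethyl-1,3-dioxolan-2-yl)ethyl]-2-methyl-5-(prop-1-en-2-yl)cyclohex-3-en-1-one | CCC1(CC[C@]2(C)C=C[C@H](CC2=NC3CCCCC3)C(C)=C)OCCO1
F6 | step 13 | 2β-hydroxy-14-oxo-3α-(tert-butyldiphenylsilyloxy)-9(10→5)abeo-eudesma-1(10),11(13)-dien-8β,12-olide | C=C1C(=O)O[C@@H]2C[C@@]3(C[C@H]12)C(C=O)=C[C@H](O)[C@@H](O[Si](c4ccccc4)(c4ccccc4)C(C)(C)C)[C@@H]3C
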